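The readings are calculated from invented constants; noise was put on by code.

Begin with the north run, where 1.1 M of electrophile met 0.741 M of nucleophile at 60 °C. There the target climbs to 30% at 12.0 min and reads 21% at 20.0 min. Turn that peak reading into a concentration: 0.330 M of target is close to half of the nucleophile charged, and this suggests a rule.

| flask | electrophile | nucleophile | free base | temperature | remark | time |
|---|---|---|---|---|---|---|
| south-east | 0.28 M | 0.741 M | 0.171 M | 45 °C | run made earlier |  |
| north | 1.1 M | 0.741 M | 0.171 M | 60 °C | run made earlier |  |
| maple | 0.57 M | 0.741 M | 0.171 M | 70 °C |  | 50 min |
| oak | 0.57 M | 0.741 M | 0.171 M | 50 °C |  | 50 min |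

- south-east (time / min: target / %): 1.50: 6; 5.00: 21; 8.00: 28; 12.0: 39; 20.0: 48; 25.0: 56; 30.0: 56
- north (time / min: target / %): 1.50: 14; 2.50: 17; 4.00: 21; 5.00: 26; 8.00: 28; 12.0: 30; 20.0: 21

(readings scatter by 2 percentage points)



- which of the two there is more of at the end, maple (target / over-reaction product)
- which of the two there is more of at the end, oak (target / over-reaction product)
- target at the end, in percent of the electrophile charged, maple
- target at the end, in percent of the electrophile charged, oak

Suppose each electrophile that reacts sets acid free, and suppose the fast step, in which acid takes a second nucleophile as protonated nucleophile, keeps up at every moment. Then you pay two nucleophiles per electrophile, and nucleophile is the limiting reagent wherever the electrophile charge exceeds the nucleophile charge divided by 2. For the north run that allows 33.7% of the electrophile, and the peak reading lies just under it. For the south-east run, with 0.28 M of electrophile, it allows 132%, so nucleophile sets no limit there, and the target reads 56% at 30.0 min, more than the north peak reading, though the two runs differ in temperature as well. If the free base took acid as quickly, the north run would allow 41.5%, further from its readings, so I leave the base out of this reckoning.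

Two amounts then remain, and for maple and oak their ratio is 65.0%: call this the nucleophile ceiling, the share of charged electrophile that the nucleophile can pay for while the base takes no acid. My own reckoning is that target stays below it in both flasks. Maple is hotter than the north run, where the target was already falling, so I expect over-reaction product to lead there. Oak is cooler, so I expect target to lead.

The forecast gives maple 15% (4% to 30%) with over-reaction product ahead and oak 38% (26% to 50%) with target ahead, since in maple “the loss has a long time to act”.

The flask gives maple 19.3% of target against 47.9% of over-reaction product, and oak 45.5% against 6.16%.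

    acid set free + free base ⇌ salt of the base (K = 1100 L mol⁻¹, k = 0.0600 L mol⁻¹ min⁻¹, Ea = 82.0 kJ mol⁻¹, ΔH = −75.0 kJ mol⁻¹)
    nucleophile + acid set free ⇌ protonated nucleophile, settled at all times (K = 700 L mol⁻¹, ΔH = −22.0 kJ mol⁻¹)
    target → over-reaction product (k = 0.00310 min⁻¹, Ea = 108 kJ mol⁻¹)
    target ⇌ isomer of the product (K = 0.490, k = 0.00630 min⁻¹, Ea = 101 kJ mol⁻¹, ΔH = −36.0 kJ mol⁻¹)
    electrophile + nucleophile → acid set free + target (k = 0.0910 L mol⁻¹ min⁻¹, Ea = 59.0 kJ mol⁻¹)
    (constants at 50 °C)

Held against the ceiling of 65.0%, oak has consumed 61.3% of its electrophile and the neighbour like maple kept at 45 °C has consumed 57.5%, both less, while maple has consumed 71.9%, more, with 0.0574 M of salt of the base standing in it. With each step taken net, the target in maple is made 3.16 times faster than it is used up at 2.76 min. At 50.0 min the net rate of making in maple is 0.411 of the net rate of using up.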